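**Retrosynthetic overview**
1. Target 27 ⇐ acetylation of alcohol 26 ⇐ C9–C10 bond: ring-closing dearomative Mukaiyama aldol of the 3-silyloxyfuran aldehyde 24 (furan → 3(2H)-furanone; sets C9 and C10 and closes the ten-membered ring).
2. 24 ⇐ C3–C4 bond: Negishi coupling of the furylzinc from silyloxyfuran 6 (two steps from 3-bromofuran) with the Z-vinyl iodide aldehyde 21.
3. 21 ⇐ cis-lactone 17 (acetonide → C8 methacrylate and C9 aldehyde).
4. 17 ⇐ C6–C7 bond: Zn-Barbier allylation/lactonisation of (Z)-3-iodobut-2-enal 10 with allylic bromide 14 (Morita–Baylis–Hillman route from (R)-glyceraldehyde acetonide, the source of C8).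
5. Ring order: γ-lactone first, the aromatic furan carried intact, then furanone and ten-membered carbocycle together in the last C–C bond-forming step.

Assumption: the target is made exactly as drawn, i.e. 6S,7S,8S,9S,10R with a 4Z alkene in germacrane numbering (C1 ketone, C2=C3 furanone alkene, C4=C5, C6 lactone carbinol, C7, C8 methacrylate carbinol, C9 acetate carbinol, C10 quaternary carbon, C11–C13 methylene lactone), used throughout; 3-bromofuran is taken as the inexpensive bulk furan feedstock.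

**Route**

Step 1
Reactants: 1 3-bromofuran
Product: 3 3-bromo-2-methylfuran, via 3-bromo-2-lithiofuran 2 (not isolated)
Conditions: LiN(i-Pr)2, THF, −78 °C; MeI, −78 → 0 °C
Reagents that add atoms: iodomethane CI
Why: LiN(i-Pr)2 removes the most acidic proton (C2–H, flanked by O and Br) without halogen–metal exchange and the 2-lithiofuran is C-methylated (directed metalation/alkylation); no stereocentre.

Step 2
Reactants: 3 3-bromo-2-methylfuran
Product: 6 triisopropyl[(2-methylfuran-3-yl)oxy]silane, via 3-lithio-2-methylfuran 4 (not isolated), via lithium 2-methylfuran-3-olate 5 (not isolated)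
Conditions: t-BuLi (2 equiv), Et2O, −78 °C; LiOOt-Bu (from t-BuOOH and n-BuLi, THF, −78 °C), −78 → −20 °C; i-Pr3SiOTf, −78 → 0 °C
Reagents that add atoms: tert-butyl hydroperoxide (used as LiOOt-Bu) CC(C)(C)OO; triisopropylsilyl trifluoromethanesulfonate CC(C)[Si](C(C)C)(C(C)C)OS(=O)(=O)C(F)(F)F
Why: Br/Li exchange at −78 °C, electrophilic oxygen transfer from the lithium peroxide to the aryllithium (known hydroxylation of organolithiums) and O-silylation of the hard furan-3-olate oxygen give the aromatic silyl enol ether; no stereocentre.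

Step 3
Reactants: 7 but-2-yn-1-ol
Product: 9 (2Z)-3-iodobut-2-en-1-ol, via cyclic vinylalanate 8 (not isolated)
Conditions: NaAlH2(OCH2CH2OCH3)2, THF, 0 → 25 °C; then I2, THF, −78 → 0 °C
Reagents that add atoms: iodine II
Why: hydroxyl-directed trans-hydroalumination puts aluminium on C3 in a five-membered alkoxyalanate and iodinolysis with retention gives the Z-vinyl iodide (I cis to CH2OH), which fixes the 4Z geometry of the target.

Step 4
Reactants: 9 (2Z)-3-iodobut-2-en-1-ol
Product: 10 (2Z)-3-iodobut-2-enal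
Conditions: MnO2, CH2Cl2, 25 °C, dark; used crude
Reagents that add atoms: none
Why: MnO2 oxidises the allylic alcohol selectively and leaves the vinyl iodide and the Z geometry untouched (allylic oxidation).

Step 5
Reactants: 11 (4R)-2,2-dimethyl-1,3-dioxolane-4-carbaldehyde; 12 methyl acrylate
Product: 13 methyl 2-{[(4R)-2,2-dimethyl-1,3-dioxolan-4-yl](hydroxy)methyl}prop-2-enoate (both carbinol epimers)
Conditions: DABCO (0.5 equiv), neat methyl acrylate, 25 °C, 5 d
Reagents that add atoms: none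
Why: Morita–Baylis–Hillman reaction; the dioxolane stereocentre (future C8) comes from the chiral pool and the new carbinol centre is irrelevant because it is destroyed in step 6.

Step 6
Reactants: 13 methyl 2-{[(4R)-2,2-dimethyl-1,3-dioxolan-4-yl](hydroxy)methyl}prop-2-enoate
Product: 14 methyl (2Z)-2-(bromomethyl)-3-[(4S)-2,2-dimethyl-1,3-dioxolan-4-yl]prop-2-enoate
Conditions: NBS, Me2S, CH2Cl2, 0 → 25 °C
Reagents that add atoms: N-bromosuccinimide O=C1CCC(=O)N1Br
Why: the bromosulfonium salt activates the allylic hydroxyl and bromide returns in SN2′ fashion to give the thermodynamically preferred (Z)-2-(bromomethyl)enoate (ester trans to the dioxolane); the acetonide survives the neutral conditions.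

Step 7
Reactants: 10 (2Z)-3-iodobut-2-enal; 14 methyl (2Z)-2-(bromomethyl)-3-[(4S)-2,2-dimethyl-1,3-dioxolan-4-yl]prop-2-enoate
Product: 17 (4S,5R)-4-[(4S)-2,2-dimethyl-1,3-dioxolan-4-yl]-5-[(1Z)-2-iodoprop-1-en-1-yl]-3-methylideneoxolan-2-one, via allylzinc bromide 15 (not isolated), via hydroxy ester 16 (not isolated)
Conditions: Zn dust, THF/sat. aq. NH4Cl, 0 → 25 °C; then PPTS (cat.), CH2Cl2, 25 °C
Reagents that add atoms: none
Why: Barbier 2-(alkoxycarbonyl)allylation with lactonisation: a chair Zimmerman–Traxler transition state with the γ-substituent (cis to CH2Zn) axial gives the 6,7-syn adduct and hence the cis-lactone, and C7 attacks on the face that carries the zinc-coordinated dioxolane oxygen (C8–H in the alkene plane to avoid A(1,3) strain, CH2O arm anti), which sets C6 and C7 relative to C8.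

Step 8
Reactants: 17 (4S,5R)-4-[(4S)-2,2-dimethyl-1,3-dioxolan-4-yl]-5-[(1Z)-2-iodoprop-1-en-1-yl]-3-methylideneoxolan-2-one
Product: 18 (4R,5R)-4-[(1S)-1,2-dihydroxyethyl]-5-[(1Z)-2-iodoprop-1-en-1-yl]-3-methylideneoxolan-2-one
Conditions: AcOH/H2O (4:1), 25 °C
Reagents that add atoms: none
Why: acid hydrolysis of the isopropylidene acetal, under which the lactone, the vinyl iodide and all stereocentres are stable.

Step 9
Reactants: 18 (4R,5R)-4-[(1S)-1,2-dihydroxyethyl]-5-[(1Z)-2-iodoprop-1-en-1-yl]-3-methylideneoxolan-2-one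
Product: 20 (1S)-1-{(2R,3S)-2-[(1Z)-2-iodoprop-1-en-1-yl]-4-methylidene-5-oxooxolan-3-yl}-2-[(triethylsilyl)oxy]ethyl 2-methylprop-2-enoate, via primary triethylsilyl ether 19 (not isolated)
Conditions: Et3SiCl (1.05 equiv), imidazole, CH2Cl2, −40 °C; then methacrylic anhydride, Et3N, DMAP (cat.), 0 °C
Reagents that add atoms: chlorotriethylsilane CC[Si](Cl)(CC)CC; methacrylic anhydride C=C(C)C(=O)OC(=O)C(C)=C
Why: the primary hydroxyl is silylated selectively at low temperature and the remaining secondary C8 hydroxyl is then acylated (DMAP-catalysed esterification) with retention.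

Step 10
Reactants: 20 (1S)-1-{(2R,3S)-2-[(1Z)-2-iodoprop-1-en-1-yl]-4-methylidene-5-oxooxolan-3-yl}-2-[(triethylsilyl)oxy]ethyl 2-methylprop-2-enoate
Product: 21 (1S)-1-{(2R,3S)-2-[(1Z)-2-iodoprop-1-en-1-yl]-4-methylidene-5-oxooxolan-3-yl}-2-oxoethyl 2-methylprop-2-enoate
Conditions: (COCl)2, DMSO, CH2Cl2, −78 → −40 °C; Et3N, −78 → −30 °C; cold pH 7 quench
Reagents that add atoms: none
Why: primary triethylsilyl ethers are oxidised directly under Swern conditions (the chlorosulfonium ion attacks the silyl ether oxygen) while esters are inert, and the cold quench protects the α-acyloxy aldehyde centre C8.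

Step 11
Reactants: 6 triisopropyl[(2-methylfuran-3-yl)oxy]silane; 21 (1S)-1-{(2R,3S)-2-[(1Z)-2-iodoprop-1-en-1-yl]-4-methylidene-5-oxooxolan-3-yl}-2-oxoethyl 2-methylprop-2-enoate
Product: 24 (1S)-1-{(2S,3S)-2-[(1Z)-2-{5-methyl-4-[(triisopropylsilyl)oxy]furan-2-yl}prop-1-en-1-yl]-4-methylidene-5-oxooxolan-3-yl}-2-oxoethyl 2-methylprop-2-enoate, via 5-lithiofuran 22 (not isolated), via furylzinc chloride 23 (not isolated)
Conditions: 6, n-BuLi, THF, −78 → 0 °C; ZnCl2, 0 °C; then 21, Pd(PPh3)4 (5 mol %), THF, 25 °C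
Reagents that add atoms: none
Why: ring α-lithiation of the furan at C5, transmetalation to zinc and Negishi coupling with the alkenyl iodide proceed with retention of the Z geometry, and the arylzinc chloride is expected to couple faster than it adds to the aldehyde at 25 °C.

Step 12
Reactants: 24 (1S)-1-{(2S,3S)-2-[(1Z)-2-{5-methyl-4-[(triisopropylsilyl)oxy]furan-2-yl}prop-1-en-1-yl]-4-methylidene-5-oxooxolan-3-yl}-2-oxoethyl 2-methylprop-2-enoate
Product: 26 (2Z,4S,8S,9S,10S,11R)-10-hydroxy-2,11-dimethyl-7-methylidene-6,12-dioxo-5,14-dioxatricyclo[9.2.1.0(4,8)]tetradeca-1(13),2-dien-9-yl 2-methylprop-2-enoate (9-O-deacetyl target), via difluoroboron aldolate 25 (not isolated)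
Conditions: slow addition of 24 to BF3·OEt2 (2 equiv), CH2Cl2 (0.001 M), −78 °C; sat. aq. NaHCO3
Reagents that add atoms: none
Why: Proposed new method: the Lewis acid activates the aldehyde and the 3-silyloxyfuran attacks through its methyl-bearing C2 (= C10), trading aromaticity for the vinylogous ester of the 3(2H)-furanone (closest known chemistry: intermolecular BF3-mediated aldol additions of 3-silyloxyfurans and Lewis acid medium-ring Mukaiyama cyclisations); only four rotatable bonds separate the termini, allylic 1,3-strain about C5–C6 (C6–H in the diene plane, C6–O turned away from the furan oxygen) sends the tether over the furan face that gives 10R, the BF3-bound carbonyl lies over the ring and away from the bulky silyloxy group (endo-type open transition state) and the C8 ester stays anti to the forming bond (polar Felkin–Anh), which gives 9S.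

Step 13
Reactants: 26 9-O-deacetyl target
Product: 27 (2Z,4S,8S,9S,10S,11R)-10-acetyloxy-2,11-dimethyl-7-methylidene-6,12-dioxo-5,14-dioxatricyclo[9.2.1.0(4,8)]tetradeca-1(13),2-dien-9-yl 2-methylprop-2-enoate (target)
Conditions: Ac2O, DMAP, pyridine, CH2Cl2, 0 → 25 °C
Reagents that add atoms: acetic anhydride CC(=O)OC(C)=O
Why: DMAP-catalysed acetylation of the hindered secondary C9 alcohol with retention; C10 is quaternary, so no centre can epimerise.

**Compound list**
1 | 3-bromofuran | Brc1ccoc1 | starting material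
2 | 3-bromo-2-lithiofuran | [Li]c1occc1Br | intermediate
3 | 3-bromo-2-methylfuran | Cc1occc1Br | intermediate
4 | 3-lithio-2-methylfuran | Cc1occc1[Li] | intermediate
5 | lithium 2-methylfuran-3-olate | Cc1occc1[O-].[Li+] | intermediate
6 | triisopropyl[(2-methylfuran-3-yl)oxy]silane | Cc1occc1O[Si](C(C)C)(C(C)C)C(C)C | intermediate
7 | but-2-yn-1-ol | CC#CCO | starting material
8 | sodium 2,2-bis(2-methoxyethoxy)-3-methyl-2,5-dihydro-1,2-oxaaluminol-2-uide (cyclic vinylalanate) | [Na+].COCCO[Al-]1(OCCOC)OCC=C1C | intermediate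
9 | (2Z)-3-iodobut-2-en-1-ol | C/C(I)=C/CO | intermediate
10 | (2Z)-3-iodobut-2-enal | C/C(I)=C/C=O | intermediate
11 | (4R)-2,2-dimethyl-1,3-dioxolane-4-carbaldehyde | O=C[C@H]1COC(C)(C)O1 | starting material
12 | methyl acrylate | C=CC(=O)OC | starting material
13 | methyl 2-{[(4R)-2,2-dimethyl-1,3-dioxolan-4-yl](hydroxy)methyl}prop-2-enoate (carbinol epimers) | COC(=O)C(=C)C(O)[C@H]1COC(C)(C)O1 | intermediate
14 | methyl (2Z)-2-(bromomethyl)-3-[(4S)-2,2-dimethyl-1,3-dioxolan-4-yl]prop-2-enoate | COC(=O)/C(CBr)=C/[C@H]1COC(C)(C)O1 | intermediate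
15 | bromo{(2Z)-3-[(4S)-2,2-dimethyl-1,3-dioxolan-4-yl]-2-(methoxycarbonyl)prop-2-en-1-yl}zinc | COC(=O)/C(C[Zn]Br)=C/[C@H]1COC(C)(C)O1 | intermediate
16 | methyl (3S,4R,5Z)-3-[(4S)-2,2-dimethyl-1,3-dioxolan-4-yl]-4-hydroxy-6-iodo-2-methylidenehept-5-enoate | COC(=O)C(=C)[C@@H]([C@@H](O)/C=C(/C)I)[C@H]1COC(C)(C)O1 | intermediate
17 | (4S,5R)-4-[(4S)-2,2-dimethyl-1,3-dioxolan-4-yl]-5-[(1Z)-2-iodoprop-1-en-1-yl]-3-methylideneoxolan-2-one (cis-lactone) | C=C1C(=O)O[C@@H](/C=C(/C)I)[C@H]1[C@H]2COC(C)(C)O2 | intermediate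
18 | (4R,5R)-4-[(1S)-1,2-dihydroxyethyl]-5-[(1Z)-2-iodoprop-1-en-1-yl]-3-methylideneoxolan-2-one | C=C1C(=O)O[C@@H](/C=C(/C)I)[C@H]1[C@H](O)CO | intermediate
19 | (4R,5R)-4-{(1S)-1-hydroxy-2-[(triethylsilyl)oxy]ethyl}-5-[(1Z)-2-iodoprop-1-en-1-yl]-3-methylideneoxolan-2-one | C=C1C(=O)O[C@@H](/C=C(/C)I)[C@H]1[C@H](O)CO[Si](CC)(CC)CC | intermediate
20 | (1S)-1-{(2R,3S)-2-[(1Z)-2-iodoprop-1-en-1-yl]-4-methylidene-5-oxooxolan-3-yl}-2-[(triethylsilyl)oxy]ethyl 2-methylprop-2-enoate | C=C1C(=O)O[C@@H](/C=C(/C)I)[C@H]1[C@H](OC(=O)C(C)=C)CO[Si](CC)(CC)CC | intermediate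
21 | (1S)-1-{(2R,3S)-2-[(1Z)-2-iodoprop-1-en-1-yl]-4-methylidene-5-oxooxolan-3-yl}-2-oxoethyl 2-methylprop-2-enoate | C=C1C(=O)O[C@@H](/C=C(/C)I)[C@H]1[C@H](OC(=O)C(C)=C)C=O | intermediate
22 | [5-methyl-4-(triisopropylsilyloxy)furan-2-yl]lithium | Cc1oc([Li])cc1O[Si](C(C)C)(C(C)C)C(C)C | intermediate
23 | chloro[5-methyl-4-(triisopropylsilyloxy)furan-2-yl]zinc | Cc1oc([Zn]Cl)cc1O[Si](C(C)C)(C(C)C)C(C)C | intermediate
24 | (1S)-1-{(2S,3S)-2-[(1Z)-2-{5-methyl-4-[(triisopropylsilyl)oxy]furan-2-yl}prop-1-en-1-yl]-4-methylidene-5-oxooxolan-3-yl}-2-oxoethyl 2-methylprop-2-enoate | C=C1C(=O)O[C@@H](/C=C(/C)c2cc(O[Si](C(C)C)(C(C)C)C(C)C)c(C)o2)[C@H]1[C@H](OC(=O)C(C)=C)C=O | intermediate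
25 | O-difluoroboryl derivative of 26 (boron aldolate at C9) | C=C(C)C(=O)O[C@H]1[C@H]2C(=C)C(=O)O[C@H]2/C=C(/C)C2=CC(=O)[C@](C)(O2)[C@H]1OB(F)F | intermediate
26 | 9-O-deacetyl target (6S,7S,8S,9S,10R; 4Z) | C=C(C)C(=O)O[C@H]1[C@H]2C(=C)C(=O)O[C@H]2/C=C(/C)C2=CC(=O)[C@](C)(O2)[C@H]1O | intermediate
27 | CNP0365569.3 (6S,7S,8S,9S,10R; 4Z) | C=C(C)C(=O)O[C@H]1[C@H]2C(=C)C(=O)O[C@H]2/C=C(/C)C2=CC(=O)[C@](C)(O2)[C@H]1OC(C)=O | target

**Step count and risks**

Total step count: 13 steps. Longest linear sequence: 9 steps (11 + 12 → 13 → 14 → 17 → 18 → 20 → 21 → 24 → 26 → 27).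

Most likely to fail, 1: step 12. It closes a medium ring, sets two stereocentres at once and exposes an allylic, furan-conjugated lactone to a Lewis acid. The fallback keeps the dearomative aldol but runs it between the fragments and closes the ring at C3–C4 instead. It sets out from 6 and 21, which are combined directly (BF3·OEt2, CH2Cl2, −78 °C) to give the open-chain aldol adduct F1, in which C9 and C10 are set under acyclic Felkin–Anh and endo control. Acetylation (Ac2O, DMAP) gives the acetate F2. Zincation of the furanone C5–H (TMPZnCl·LiCl, THF, 25 °C, by analogy with the zincation of chromones next to the ring oxygen) gives the furanone-5-ylzinc chloride F3. Intramolecular Negishi coupling with the Z-vinyl iodide (Pd(PPh3)4, high dilution) then comes back to the route at 27.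

Most likely to fail, 2: step 7. The sense of induction from C8 to C7 with the acetonide is model-based and not secured by a direct precedent; the opposite face would give the 6,7-diastereomer pair. The fallback replaces the weakly coordinating acetonide by a free hydroxyl, which binds indium in water and directs the addition. It sets out from 14, which is first hydrolysed (AcOH/H2O) to the diol bromide F4. Indium-mediated coupling of F4 with 10 in THF/H2O gives the triol ester F5, and lactonisation onto the C6 hydroxyl (PPTS, CH2Cl2) comes back to the route at 18.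

Most likely to fail, 3: step 11. A nucleophilic furylzinc reagent and zinc salts meet an electrophilic, epimerisable α-acyloxy aldehyde. The fallback changes the coupling manifold to a neutral one. It sets out from 6, which is lithiated (n-BuLi) and quenched with Bu3SnCl to give the furylstannane F6. Stille coupling of F6 with 21 (Pd2(dba)3, AsPh3, CuI, DMF, 25 °C) comes back to the route at 24.

Further compounds
F1 | step 12 | (1S,2S)-2-hydroxy-1-{(2R,3S)-2-[(1Z)-2-iodoprop-1-en-1-yl]-4-methylidene-5-oxooxolan-3-yl}-2-[(2R)-2-methyl-3-oxo-2,3-dihydrofuran-2-yl]ethyl 2-methylprop-2-enoate | C=C(C)C(=O)O[C@@H]([C@H]1C(=C)C(=O)O[C@H]1/C=C(/C)I)[C@H](O)[C@@]1(C)OC=CC1=O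
F2 | step 12 | 2-O-acetyl derivative of F1 | C=C(C)C(=O)O[C@@H]([C@H]1C(=C)C(=O)O[C@H]1/C=C(/C)I)[C@H](OC(C)=O)[C@@]1(C)OC=CC1=O
F3 | step 12 | furanone-5-ylzinc chloride derived from F2 | C=C(C)C(=O)O[C@@H]([C@H]1C(=C)C(=O)O[C@H]1/C=C(/C)I)[C@H](OC(C)=O)[C@@]1(C)OC([Zn]Cl)=CC1=O
F4 | step 7 | methyl (2Z,4S)-2-(bromomethyl)-4,5-dihydroxypent-2-enoate | COC(=O)/C(CBr)=C/[C@H](O)CO
F5 | step 7 | methyl (3S,4R,5Z)-3-[(1S)-1,2-dihydroxyethyl]-4-hydroxy-6-iodo-2-methylidenehept-5-enoate | COC(=O)C(=C)[C@@H]([C@@H](O)/C=C(/C)I)[C@H](O)CO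
F6 | step 11 | tributyl[5-methyl-4-(triisopropylsilyloxy)furan-2-yl]stannane | CCCC[Sn](CCCC)(CCCC)c1cc(O[Si](C(C)C)(C(C)C)C(C)C)c(C)o1
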